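**Strategy.** The route rests on excising the C12–C13 bridge from the bicyclo[3.2.1]octane (rings C and D). Both ring C bonds that hold this bridge, C11–C12 and C13–C14, end at carbinol carbons, so C11 and C14 are traced back to two cis formyl groups on C9 and C8 of a preformed spiro-lactone. In one operation SmI2 converts the C14 aldehyde, which sits β to the lactone carbonyl C7, into a chelated ketyl that closes ring D onto a pendant vinyl group; the C12 radical then closes ring C on the C11 aldehyde. The precursor is a spiro-lactone 1,4-dialdehyde whose quaternary C8 carries a penta-1,4-dien-2-yl chain (C15, C16, C13, C12).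

Key step: step 17

Remark: atoms are numbered as in ent-kaurane (ring A: C1–C5 and C10; lactone ring: C7, C8, C9, C10, C20 and O; ring C: C8, C9, C11–C14; ring D: C8, C14, C13, C16, C15); compounds 1, 3, 11, 13, 19 and 22 are taken as catalogue chemicals.

**Route**

Step 1
Reactants: 1 2,4,4-trimethylcyclohex-2-en-1-one
Product: 2 (S)-2,4,4-trimethylcyclohex-2-en-1-ol
Conditions: (R)-2-methyl-CBS-oxazaborolidine (10 mol %), BH3·SMe2, THF, −20 °C; MeOH quench
Reagents that add atoms: none
Why: CBS reduction of an α-substituted cyclic enone is 1,2-selective, and the (R)-oxazaborolidine should deliver hydride to give the (S)-carbinol, the only stereocentre of the route set by a chiral reagent (it becomes C1).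

Step 2
Reactants: 2 (S)-2,4,4-trimethylcyclohex-2-en-1-ol; 3 tributyl(iodomethyl)stannane
Product: 4 tributyl{[(1S)-2,4,4-trimethylcyclohex-2-en-1-yl]oxymethyl}stannane
Conditions: KH, 18-crown-6 (cat.), THF, 0 °C to rt
Reagents that add atoms: none
Why: Williamson etherification of the potassium alkoxide with the primary iodide should proceed without touching the stereocentre.

Step 3
Reactants: 4 tributyl{[(1S)-2,4,4-trimethylcyclohex-2-en-1-yl]oxymethyl}stannane
Product: 5 [(1R)-2,6,6-trimethylcyclohex-2-en-1-yl]methanol ((R)-α-cyclogeraniol)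
Conditions: n-BuLi, THF, −78 to −20 °C; aq. NH4Cl
Reagents that add atoms: none
Why: Tin–lithium exchange followed by the [2,3]-Wittig–Still rearrangement should transfer the C1–O chirality suprafacially to C5, forming C5–C6 on the ring face that carried the oxygen.

Step 4
Reactants: 5 (R)-α-cyclogeraniol
Product: 6 cis-epoxy alcohol (oxirane on C1–C10 with its oxygen on the face of the C5 hydroxymethyl group)
Conditions: VO(acac)2 (2 mol %), t-BuOOH, CH2Cl2, 0 °C to rt
Reagents that add atoms: tert-butyl hydroperoxide, CC(C)(C)OO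
Why: Vanadium-catalysed hydroxyl-directed epoxidation of the homoallylic alcohol should deliver oxygen syn to CH2OH, which places the future C1 oxygen cis to C6.

Step 5
Reactants: 6 cis-epoxy alcohol
Product: 7 tert-butyldiphenylsilyl ether of 6
Conditions: TBDPSCl, imidazole, DMF, rt
Reagents that add atoms: tert-butyldiphenylsilyl chloride, CC(C)(C)[Si](Cl)(c1ccccc1)c1ccccc1
Why: Standard silylation of the primary alcohol gives a group that should last until the final step.

Step 6
Reactants: 7 silyl ether of the epoxide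
Product: 8 (1S,3R)-3-[(tert-butyldiphenylsilyloxy)methyl]-4,4-dimethyl-2-methylidenecyclohexan-1-ol
Conditions: Et2Al(TMP) (from LiTMP and Et2AlCl), toluene, 0 °C to rt
Reagents that add atoms: none
Why: Aluminium amide-promoted isomerisation of a trisubstituted epoxide to an allylic alcohol should take a proton from the C20 methyl group in a syn β-elimination (H5 is anti to the oxirane oxygen), which leaves the C1–O bond and its configuration intact.

Step 7
Reactants: 8 exo-methylene allylic alcohol
Product: 9 spiro-epoxy alcohol (oxirane on C10–C20 with its oxygen cis to 1-OH)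
Conditions: VO(acac)2 (2 mol %), t-BuOOH, CH2Cl2, 0 °C
Reagents that add atoms: tert-butyl hydroperoxide, CC(C)(C)OO
Why: Hydroxyl-directed allylic epoxidation should be fast on the 1,1-disubstituted alkene, and the configuration of the spiro carbon is of no consequence because C10 becomes a radical in step 9.

Step 8
Reactants: 9 spiro-epoxy alcohol
Product: 10 1-O-triethylsilyl ether of 9
Conditions: TESCl, imidazole, DMAP (cat.), DMF, rt
Reagents that add atoms: triethylsilyl chloride, CC[Si](Cl)(CC)CC
Why: Silylation gives a base-stable group at O1, chosen because an acetate there could undergo intramolecular Claisen acyl transfer to the C8 enolate in step 10.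

Step 9
Reactants: 10 silylated spiro-epoxide; 11 2,2,2-trifluoroethyl acrylate
Product: 12 spiro-δ-lactone (C7 lactone carbonyl, C8H2, C9H2, spiro C10, C20H2–O; 1-OTES, 6-OTBDPS)
Conditions: Cp2TiCl2 (20 mol %), Zn dust, 2,4,6-collidine·HCl, THF, rt
Reagents that add atoms: none
Why: Titanocene-catalysed reductive epoxide opening (trivalent titanium) should give the tertiary C10 radical, whose Giese addition to the acrylate from the face opposite the cis C1 and C5 substituents sets C10, and the hydroxy ester then lactonises with loss of trifluoroethanol.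

Step 10
Reactants: 12 spiro-δ-lactone; 13 N-methoxy-N-methylacetamide
Product: 14 8-acetyl lactone (β-keto lactone, C8 epimers and enol)
Conditions: LiHMDS (2.2 equiv), THF, −78 to 0 °C; aq. NH4Cl
Reagents that add atoms: none
Why: Claisen-type C-acylation of the lactone enolate with a Weinreb amide should stop at the ketone because the tetrahedral adduct is stable until work-up.

Step 11
Reactants: 14 8-acetyl lactone
Product: 16 8-acetyl-8,9-unsaturated lactone (1-OTES), via 8-phenylselanyl β-keto lactone 15 (not isolated)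
Conditions: PhSeCl, pyridine, CH2Cl2, 0 °C; then 30% H2O2, 0 °C to rt
Reagents that add atoms: none
Why: α-Selenenylation of the β-dicarbonyl followed by selenoxide syn-elimination can only use the C9 hydrogens, so the C8=C9 double bond should form regiospecifically.

Step 12
Reactants: 16 unsaturated acetyl lactone (1-OTES)
Product: 18 unsaturated acetyl lactone 1-acetate, via 1-hydroxy enone-lactone 17 (not isolated)
Conditions: HF·pyridine, THF, 0 °C; then pyridine, Ac2O, DMAP, rt
Reagents that add atoms: acetic anhydride, CC(=O)OC(C)=O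
Why: The secondary triethylsilyl ether should be cleaved much faster than the primary TBDPS ether, and acetylation then installs the C1 acetate before any other hydroxyl group exists.

Step 13
Reactants: 18 unsaturated acetyl lactone 1-acetate; 19 2,2-dimethyl-1,3-dioxole
Product: 20 cyclobutane photoadduct (cis-fused at C8–C9; C11 and C14 as acetonide-protected carbinols, exo isomer drawn)
Conditions: hν (350 nm, Pyrex), 19 (10 equiv), CH2Cl2, −40 °C
Reagents that add atoms: none
Why: Enone–alkene [2+2] photocycloaddition of the 2-acyl enoate with the electron-rich dioxole should give the cis-fused cyclobutane by addition to the face of C8=C9 next to the small C1 acetoxy group and away from the C5 CH2OTBDPS group, which sets C8 and C9 with C11 and C14 cis (the acetal carbons lose their configuration in step 16).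

Step 14
Reactants: 20 cyclobutane photoadduct
Product: 21 enol triflate of the C8 acetyl group
Conditions: KHMDS (1.05 equiv), THF, −78 °C; PhNTf2
Reagents that add atoms: N-phenylbis(trifluoromethanesulfonimide), O=S(=O)(N(c1ccccc1)S(=O)(=O)C(F)(F)F)C(F)(F)F
Why: Kinetic enolisation can only occur at the acetyl methyl group (C8 is quaternary and the methyl ketone is far more acidic than the acetate), so O-triflation should give the 1,1-disubstituted vinyl triflate.

Step 15
Reactants: 21 enol triflate; 22 allyltributylstannane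
Product: 23 8-(penta-1,4-dien-2-yl) cyclobutane acetonide
Conditions: Pd(PPh3)4 (5 mol %), LiCl, THF, 65 °C
Reagents that add atoms: none
Why: Stille coupling of a vinyl triflate with an allylstannane should give the skipped diene that carries C15 (masked as C=CH2), C16, C13 and C12.

Step 16
Reactants: 23 dienyl cyclobutane acetonide
Product: 25 11,14-dialdehyde (cis formyl groups on C9 and C8), via cyclobutane-11,14-diol 24 (not isolated)
Conditions: H5IO6, EtOAc, rt; used crude
Reagents that add atoms: none
Why: Periodic acid should hydrolyse the acetonide and cleave the cis-diol in one pot (glycol cleavage), opening the cyclobutane without touching the alkenes.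

Step 17
Reactants: 25 11,14-dialdehyde
Product: 26 tetracyclic 11,14-diol with 15-methylidene group
Conditions: SmI2 (3 equiv), THF (high dilution, no proton source), −78 to 0 °C; aq. NH4Cl
Reagents that add atoms: none
Why: SmI2 should reduce the C14 formyl group selectively because it is β to the lactone carbonyl C7 and forms a chelated trivalent-samarium ketyl, which closes ring D by 5-exo-trig addition to C13 of the vinyl group (C13–C14); the C12 radical so formed closes ring C by 6-exo-trig addition to the C11 formyl carbon (C11–C12), and the alkoxyl radical is reduced by a second SmI2. The closest known reaction type is the SmI2 ketyl–olefin cyclisation of alkenyl β-dicarbonyl compounds run in sequence with capture of the cyclised radical or organosamarium by a carbonyl group. At C14, chelation should place O14 cis to C7 on ring D, and the usual anti preference of ketyl–olefin closures should place C12 trans to O14, which fixes C13 and leaves C12 cis to C9, the only arrangement from which it can reach C11. At C11 the oxygen should end up axial on ring C and anti to C10, because the epimer would force it into a syn-pentane contact with ring A. The step needs chemoselectivity between the two aldehydes and rate selectivity for 5-exo closure over 1,2-vinyl shift and pinacol coupling; chelation at C14, low temperature and high dilution are relied on for this.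

Step 18
Reactants: 26 tetracyclic diol with 15-methylidene group
Product: 28 15-ketone, via secondary ozonide 27 (not isolated)
Conditions: O3, CH2Cl2, −78 °C; then Me2S, −78 °C to rt
Reagents that add atoms: ozone, [O-][O+]=O
Why: Ozonolysis of the only alkene should unmask the C15 ketone under neutral conditions that spare the β-hydroxy ketone.

Step 19
Reactants: 28 15-ketone
Product: 30 16-methylidene-15-ketone (6-OTBDPS), via β-anilinomethyl ketone 29 (not isolated)
Conditions: (CH2O)n, PhNHMe·CF3CO2H, THF, 65 °C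
Reagents that add atoms: formaldehyde (as paraformaldehyde), C=O
Why: Mannich-type α-methylenation should occur at C16, the only enolisable position of the ketone, under mildly acidic conditions that tolerate free hydroxyl groups and the acetate.

Step 20
Reactants: 30 enone silyl ether
Product: 31 CNP0225182.1 (1-acetoxy-6,11,14-trihydroxy-15-oxo-6,7-seco-ent-kaur-16-en-7,20-olide, stereochemistry as in the SMILES)
Conditions: HF·pyridine, pyridine/THF, 0 °C to rt
Reagents that add atoms: none
Why: Buffered fluoride desilylation should free the C6 primary alcohol without affecting the enone, the β-hydroxy ketone, the lactone or the acetate.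

**Compound list**

1 | 2,4,4-trimethylcyclohex-2-en-1-one | CC1=CC(C)(C)CCC1=O | starting material
2 | (S)-2,4,4-trimethylcyclohex-2-en-1-ol | CC1=CC(C)(C)CC[C@@H]1O | intermediate
3 | tributyl(iodomethyl)stannane | CCCC[Sn](CCCC)(CCCC)CI | starting material
4 | tributyl{[(1S)-2,4,4-trimethylcyclohex-2-en-1-yl]oxymethyl}stannane | CC1=CC(C)(C)CC[C@@H]1OC[Sn](CCCC)(CCCC)CCCC | intermediate
5 | [(1R)-2,6,6-trimethylcyclohex-2-en-1-yl]methanol, (R)-α-cyclogeraniol | CC1=CCCC(C)(C)[C@H]1CO | intermediate
6 | cis-epoxy alcohol (C1–C10 oxirane, oxygen on the face of CH2OH) | C[C@]12O[C@H]1CCC(C)(C)[C@H]2CO | intermediate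
7 | TBDPS ether of 6 | C[C@]12O[C@H]1CCC(C)(C)[C@H]2CO[Si](c1ccccc1)(c1ccccc1)C(C)(C)C | intermediate
8 | (1S,3R)-3-[(tert-butyldiphenylsilyloxy)methyl]-4,4-dimethyl-2-methylidenecyclohexan-1-ol | C=C1[C@@H](O)CCC(C)(C)[C@H]1CO[Si](c1ccccc1)(c1ccccc1)C(C)(C)C | intermediate
9 | spiro-epoxy alcohol (C10–C20 oxirane, oxygen cis to 1-OH) | C1O[C@]12[C@@H](O)CCC(C)(C)[C@H]2CO[Si](c1ccccc1)(c1ccccc1)C(C)(C)C | intermediate
10 | 1-O-triethylsilyl ether of 9 | C1O[C@]12[C@@H](O[Si](CC)(CC)CC)CCC(C)(C)[C@H]2CO[Si](c1ccccc1)(c1ccccc1)C(C)(C)C | intermediate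
11 | 2,2,2-trifluoroethyl acrylate | C=CC(=O)OCC(F)(F)F | starting material
12 | spiro-δ-lactone (1-OTES, 6-OTBDPS; C9 trans to O1 and C6 on ring A) | O=C1OC[C@]2([C@@H](O[Si](CC)(CC)CC)CCC(C)(C)[C@H]2CO[Si](c3ccccc3)(c3ccccc3)C(C)(C)C)CC1 | intermediate
13 | N-methoxy-N-methylacetamide | CC(=O)N(C)OC | starting material
14 | 8-acetyl spiro-lactone (C8 epimers and enol, inconsequential) | O=C1OC[C@]2([C@@H](O[Si](CC)(CC)CC)CCC(C)(C)[C@H]2CO[Si](c3ccccc3)(c3ccccc3)C(C)(C)C)CC1C(C)=O | intermediate
15 | 8-acetyl-8-phenylselanyl spiro-lactone (C8 epimers) | O=C1OC[C@]2([C@@H](O[Si](CC)(CC)CC)CCC(C)(C)[C@H]2CO[Si](c3ccccc3)(c3ccccc3)C(C)(C)C)CC1([Se]c3ccccc3)C(C)=O | intermediate (not isolated)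
16 | 8-acetyl-8,9-unsaturated spiro-lactone, 1-OTES | O=C1OC[C@]2([C@@H](O[Si](CC)(CC)CC)CCC(C)(C)[C@H]2CO[Si](c3ccccc3)(c3ccccc3)C(C)(C)C)C=C1C(C)=O | intermediate
17 | 8-acetyl-8,9-unsaturated spiro-lactone, 1-OH | O=C1OC[C@]2([C@@H](O)CCC(C)(C)[C@H]2CO[Si](c3ccccc3)(c3ccccc3)C(C)(C)C)C=C1C(C)=O | intermediate (not isolated)
18 | 8-acetyl-8,9-unsaturated spiro-lactone, 1-OAc | O=C1OC[C@]2([C@@H](OC(C)=O)CCC(C)(C)[C@H]2CO[Si](c3ccccc3)(c3ccccc3)C(C)(C)C)C=C1C(C)=O | intermediate
19 | 2,2-dimethyl-1,3-dioxole | CC1(C)OC=CO1 | starting material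
20 | cyclobutane photoadduct (cis-fused at C8–C9, C11/C14 acetonide, exo isomer) | CC(=O)[C@@]12C(=O)OC[C@]3([C@@H](OC(C)=O)CCC(C)(C)[C@H]3CO[Si](c4ccccc4)(c4ccccc4)C(C)(C)C)[C@@H]1[C@H]1OC(C)(C)O[C@H]12 | intermediate
21 | enol triflate of 20 | C=C(OS(=O)(=O)C(F)(F)F)[C@@]12C(=O)OC[C@]3([C@@H](OC(C)=O)CCC(C)(C)[C@H]3CO[Si](c4ccccc4)(c4ccccc4)C(C)(C)C)[C@@H]1[C@H]1OC(C)(C)O[C@H]12 | intermediate
22 | allyltributylstannane | C=CC[Sn](CCCC)(CCCC)CCCC | starting material
23 | 8-(penta-1,4-dien-2-yl) cyclobutane acetonide | C=CCC(=C)[C@@]12C(=O)OC[C@]3([C@@H](OC(C)=O)CCC(C)(C)[C@H]3CO[Si](c4ccccc4)(c4ccccc4)C(C)(C)C)[C@@H]1[C@H]1OC(C)(C)O[C@H]12 | intermediate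
24 | cyclobutane-11,14-diol | C=CCC(=C)[C@@]12C(=O)OC[C@]3([C@@H](OC(C)=O)CCC(C)(C)[C@H]3CO[Si](c4ccccc4)(c4ccccc4)C(C)(C)C)[C@@H]1[C@@H](O)[C@H]2O | intermediate (not isolated)
25 | 11,14-dialdehyde (cis on the lactone ring; C8 also carries the dienyl chain) | C=CCC(=C)[C@@]1(C=O)C(=O)OC[C@]2([C@@H](OC(C)=O)CCC(C)(C)[C@H]2CO[Si](c3ccccc3)(c3ccccc3)C(C)(C)C)[C@@H]1C=O | intermediate
26 | tetracyclic 11,14-diol, 15-methylidene, 6-OTBDPS | C1C(=C)[C@@]23C(=O)OC[C@]4([C@@H](OC(C)=O)CCC(C)(C)[C@H]4CO[Si](c5ccccc5)(c5ccccc5)C(C)(C)C)[C@@H]2[C@@H](O)C[C@@H]1[C@H]3O | intermediate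
27 | secondary ozonide of 26 (spiro-1,2,4-trioxolane at C15, either epimer) | C1C2(OCOO2)[C@@]34C(=O)OC[C@]5([C@@H](OC(C)=O)CCC(C)(C)[C@H]5CO[Si](c6ccccc6)(c6ccccc6)C(C)(C)C)[C@@H]3[C@@H](O)C[C@@H]1[C@H]4O | intermediate (not isolated)
28 | 15-ketone, 6-OTBDPS | C1C(=O)[C@@]23C(=O)OC[C@]4([C@@H](OC(C)=O)CCC(C)(C)[C@H]4CO[Si](c5ccccc5)(c5ccccc5)C(C)(C)C)[C@@H]2[C@@H](O)C[C@@H]1[C@H]3O | intermediate
29 | 16-[(N-methylanilino)methyl]-15-ketone (C16 epimers) | CN(CC1C(=O)[C@@]23C(=O)OC[C@]4([C@@H](OC(C)=O)CCC(C)(C)[C@H]4CO[Si](c5ccccc5)(c5ccccc5)C(C)(C)C)[C@@H]2[C@@H](O)C[C@@H]1[C@H]3O)c1ccccc1 | intermediate (not isolated)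
30 | 16-methylidene-15-ketone, 6-OTBDPS | C=C1C(=O)[C@@]23C(=O)OC[C@]4([C@@H](OC(C)=O)CCC(C)(C)[C@H]4CO[Si](c5ccccc5)(c5ccccc5)C(C)(C)C)[C@@H]2[C@@H](O)C[C@@H]1[C@H]3O | intermediate
31 | CNP0225182.1 | C=C1C(=O)[C@@]23C(=O)OC[C@]4([C@@H](OC(C)=O)CCC(C)(C)[C@H]4CO)[C@@H]2[C@@H](O)C[C@@H]1[C@H]3O | target

**Step count and risks**

Total step count: 20. Longest linear sequence: 20 steps (fully linear from 1).

Steps most likely to fail:

1. Step 17. The C14 ketyl may undergo a 1,2-vinyl shift by 3-exo closure onto the neighbouring C15 methylidene group faster than it closes ring D. The two cis formyl groups may couple with each other in a pinacol fashion. Reduction may also start at C11 and close a six-membered ring onto C13. The fallback sets out from 23 and returns at 26. Cross-metathesis of 23 with tert-butyl acrylate (second-generation Hoveyda–Grubbs catalyst) would give the (E)-enoate F1, and H5IO6 as in step 16 would give the dialdehyde enoate F2. With SmI2, LiBr and t-BuOH the C14 ketyl would now add to the activated C13 in a fast conjugate 5-exo closure, and the samarium enolate at C12 would close ring C by aldol addition to the C11 aldehyde, giving the tert-butyl ester F3. ZnBr2 in CH2Cl2 would give the β-hydroxy acid F4, and a photoredox hydrodecarboxylation (acridinium photocatalyst, catalytic PhSSPh, blue light) would return 26.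

2. Step 13. The excited enone-lactone may be diverted by the electron-rich dioxole into oxetane formation or hetero-Diels–Alder addition, or the hindered trisubstituted alkene may react too slowly. The fallback sets out from 18 and returns at 20. Photocycloaddition with (E)-1,2-dichloroethene as an acetylene equivalent would give the dichlorocyclobutane F5, and zinc dust would give the cyclobutene F6. OsO4 (cat.) with N-methylmorpholine N-oxide would dihydroxylate the only alkene from the convex face to the cis-diol F7, and 2,2-dimethoxypropane with PPTS would give 20. This fallback does not improve facial selectivity.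

3. Step 19. Hot, mildly acidic Mannich conditions may trigger retro-aldol cleavage of the C8–C14 bond of the β-hydroxy ketone or hemiketalisation of the C15 ketone. The fallback sets out from 28 and returns at 31. TESOTf and 2,6-lutidine would give the 11,14-bis(triethylsilyl) ether F8, which can no longer undergo retro-aldol cleavage. The same formaldehyde/anilinium methylenation would then pass through the Mannich base F9 to the protected enone F10, and HF·pyridine would remove all three silyl groups to give 31.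

**Further compounds**

F1 | step 17 | tert-butyl (E)-enoate from cross-metathesis of 23 | CC(C)(C)OC(=O)/C=C/CC(=C)[C@@]12C(=O)OC[C@]3([C@@H](OC(C)=O)CCC(C)(C)[C@H]3CO[Si](c4ccccc4)(c4ccccc4)C(C)(C)C)[C@@H]1[C@H]1OC(C)(C)O[C@H]12
F2 | step 17 | 11,14-dialdehyde bearing the tert-butyl enoate chain | CC(C)(C)OC(=O)/C=C/CC(=C)[C@@]1(C=O)C(=O)OC[C@]2([C@@H](OC(C)=O)CCC(C)(C)[C@H]2CO[Si](c3ccccc3)(c3ccccc3)C(C)(C)C)[C@@H]1C=O
F3 | step 17 | tetracyclic diol with tert-butoxycarbonyl group at C12 (C12 epimers) | C1C(=C)[C@@]23C(=O)OC[C@]4([C@@H](OC(C)=O)CCC(C)(C)[C@H]4CO[Si](c5ccccc5)(c5ccccc5)C(C)(C)C)[C@@H]2[C@@H](O)C(C(=O)OC(C)(C)C)[C@@H]1[C@H]3O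
F4 | step 17 | tetracyclic diol with carboxyl group at C12 (C12 epimers) | C1C(=C)[C@@]23C(=O)OC[C@]4([C@@H](OC(C)=O)CCC(C)(C)[C@H]4CO[Si](c5ccccc5)(c5ccccc5)C(C)(C)C)[C@@H]2[C@@H](O)C(C(=O)O)[C@@H]1[C@H]3O
F5 | step 13 | 11,14-dichlorocyclobutane photoadduct (chlorine configurations undefined) | CC(=O)[C@@]12C(=O)OC[C@]3([C@@H](OC(C)=O)CCC(C)(C)[C@H]3CO[Si](c4ccccc4)(c4ccccc4)C(C)(C)C)[C@@H]1C(Cl)C2Cl
F6 | step 13 | cis-fused cyclobutene (C11=C14) | CC(=O)[C@@]12C(=O)OC[C@]3([C@@H](OC(C)=O)CCC(C)(C)[C@H]3CO[Si](c4ccccc4)(c4ccccc4)C(C)(C)C)[C@@H]1C=C2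
F7 | step 13 | 8-acetyl cyclobutane-11,14-diol (exo cis-diol) | CC(=O)[C@@]12C(=O)OC[C@]3([C@@H](OC(C)=O)CCC(C)(C)[C@H]3CO[Si](c4ccccc4)(c4ccccc4)C(C)(C)C)[C@@H]1[C@@H](O)[C@H]2O
F8 | step 19 | 15-ketone 11,14-bis(triethylsilyl) ether | C1C(=O)[C@@]23C(=O)OC[C@]4([C@@H](OC(C)=O)CCC(C)(C)[C@H]4CO[Si](c5ccccc5)(c5ccccc5)C(C)(C)C)[C@@H]2[C@@H](O[Si](CC)(CC)CC)C[C@@H]1[C@H]3O[Si](CC)(CC)CC
F9 | step 19 | Mannich base of F8 (C16 epimers, not isolated) | CN(CC1C(=O)[C@@]23C(=O)OC[C@]4([C@@H](OC(C)=O)CCC(C)(C)[C@H]4CO[Si](c5ccccc5)(c5ccccc5)C(C)(C)C)[C@@H]2[C@@H](O[Si](CC)(CC)CC)C[C@@H]1[C@H]3O[Si](CC)(CC)CC)c1ccccc1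
F10 | step 19 | 16-methylidene-15-ketone 11,14-bis(triethylsilyl) ether | C=C1C(=O)[C@@]23C(=O)OC[C@]4([C@@H](OC(C)=O)CCC(C)(C)[C@H]4CO[Si](c5ccccc5)(c5ccccc5)C(C)(C)C)[C@@H]2[C@@H](O[Si](CC)(CC)CC)C[C@@H]1[C@H]3O[Si](CC)(CC)CC
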